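**Retrosynthetic overview**
1. Target 20 ⇐ silyl ether 18 ⇐ 1,2-shift of the angular C-10 side chain to C-9 in trans-decalin 17 (exocyclic C-9 methylene), ending with loss of H-1 to give the C-1/C-10 alkene.
2. 17 ⇐ enoate 15 by Li/NH3 reductive methylation (sets C-5 and C-4); 15 ⇐ keto-enoate 12 by C-8 methylation and C-9 methylenation.
3. 12 ⇐ dione-enoate 10 by a desymmetrising copper hydride reductive aldol and dehydration; this closes ring A and sets C-10, a relay stereocentre that is erased in the key step.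
4. 10 ⇐ cyclohexane-1,3-dione (ring B, bought) + lactol 3 (reductive alkylation) + acrolein (Michael addition) + Wittig reagent.
5. Ring order: ring B is purchased, ring A is closed in step 6; C-13 comes from asymmetric hydrogenation of lactone 1.

Convention: locants C-1 to C-20 are the halimane locants of the target (C-4 carries the ester, C-5 and C-10 are the ring-fusion carbons, C-9 is the quaternary carbon of ring B, C-13 the side-chain methine); β is the face of the C-10 side chain in 11–17.
Assumption: the catalyst antipodes written in steps 1 and 6 are the ones expected to give the configurations drawn and are confirmed on the first run; compound 1 is taken as a catalogue compound.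

Step 1
Reactants: 1 4-methyl-5,6-dihydro-2H-pyran-2-one
Product: 2 (R)-4-methyltetrahydro-2H-pyran-2-one
Conditions: Ru(OAc)2[(R)-BINAP] (1 mol %), H2 (80 atm), MeOH/CH2Cl2, 50 °C
Reagents that add atoms: none
Why: Noyori-type asymmetric hydrogenation of a β-substituted unsaturated lactone, in which the coordinating lactone carbonyl directs hydride delivery to one alkene face and sets the future C-13 (R in the lactone, S in the chain after the priority switch).

Step 2
Reactants: 2 (R)-4-methyltetrahydro-2H-pyran-2-one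
Product: 3 (4R)-4-methyltetrahydro-2H-pyran-2-ol
Conditions: i-Bu2AlH (1.05 equiv), CH2Cl2, −78 °C; Rochelle salt work-up
Reagents that add atoms: none
Why: partial lactone reduction stops at the aluminium hemiacetal at low temperature, giving the lactol as a latent 5-hydroxy aldehyde without touching the remote stereocentre.

Step 3
Reactants: 3 (4R)-4-methyltetrahydro-2H-pyran-2-ol; 4 cyclohexane-1,3-dione
Product: 6 2-[(3S)-5-hydroxy-3-methylpentyl]cyclohexane-1,3-dione, via Knoevenagel adduct 5 (not isolated)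
Conditions: Hantzsch ester (diethyl 2,6-dimethyl-1,4-dihydropyridine-3,5-dicarboxylate, 1.05 equiv), L-proline (20 mol %), CH2Cl2, 25 °C
Reagents that add atoms: none
Why: three-component reductive alkylation (proline-mediated Knoevenagel condensation of the open lactol form, then fast transfer hydrogenation of the alkylidene dione) gives clean C-alkylation of the dione and forms the C-10/C-11 bond.

Step 4
Reactants: 6 2-[(3S)-5-hydroxy-3-methylpentyl]cyclohexane-1,3-dione; 7 acrolein
Product: 9 methyl (2E)-5-{1-[(3S)-5-hydroxy-3-methylpentyl]-2,6-dioxocyclohexyl}pent-2-enoate, via aldehyde 8 (not isolated)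
Conditions: Et3N (10 mol %), EtOAc, 25 °C; then Ph3P=CHCO2Me (1.2 equiv), CH2Cl2, 25 °C
Reagents that add atoms: methyl (triphenylphosphoranylidene)acetate, COC(=O)C=P(c1ccccc1)(c1ccccc1)c1ccccc1
Why: Michael addition of the acidic 2-alkyl-1,3-dione to acrolein builds the (still prochiral) quaternary C-10, and the stabilised Wittig ylide converts the aldehyde chemoselectively into the (E)-enoate.

Step 5
Reactants: 9 methyl (2E)-5-{1-[(3S)-5-hydroxy-3-methylpentyl]-2,6-dioxocyclohexyl}pent-2-enoate
Product: 10 methyl (2E)-5-{1-[(3S)-5-{[tert-butyl(dimethyl)silyl]oxy}-3-methylpentyl]-2,6-dioxocyclohexyl}pent-2-enoate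
Conditions: TBSCl (1.2 equiv), imidazole, DMF, 0 → 25 °C
Reagents that add atoms: tert-butyldimethylsilyl chloride, CC(C)(C)[Si](C)(C)Cl
Why: standard silylation of the primary alcohol, giving an ether that survives the enolate, titanium and dissolving-metal steps ahead.

Step 6
Reactants: 10 methyl (2E)-5-{1-[(3S)-5-{[tert-butyl(dimethyl)silyl]oxy}-3-methylpentyl]-2,6-dioxocyclohexyl}pent-2-enoate
Product: 11 methyl (1S,4aR,8aS)-4a-[(3S)-5-{[tert-butyl(dimethyl)silyl]oxy}-3-methylpentyl]-8a-hydroxy-5-oxodecahydronaphthalene-1-carboxylate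
Conditions: Cu(OAc)2·H2O (5 mol %), (R)-DTBM-SEGPHOS (5.5 mol %), PhSiH3 (1.2 equiv), toluene, −40 → 0 °C; aq NaHCO3/MeOH work-up
Reagents that add atoms: none
Why: copper hydride catalysed reductive aldol cyclisation (conjugate reduction, then intramolecular aldol of the chiral copper enolate through a chair transition state onto one of the two diastereotopic ketones) closes ring A cis-fused and fixes C-10 under catalyst control.

Step 7
Reactants: 11 methyl (1S,4aR,8aS)-4a-[(3S)-5-{[tert-butyl(dimethyl)silyl]oxy}-3-methylpentyl]-8a-hydroxy-5-oxodecahydronaphthalene-1-carboxylate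
Product: 12 methyl (4aR)-4a-[(3S)-5-{[tert-butyl(dimethyl)silyl]oxy}-3-methylpentyl]-5-oxo-2,3,4,4a,5,6,7,8-octahydronaphthalene-1-carboxylate
Conditions: SOCl2 (1.5 equiv), pyridine, CH2Cl2, 0 °C; then DBU (0.2 equiv), 25 °C
Reagents that add atoms: none
Why: dehydration of the tertiary aldol through its chlorosulfite (anti E2 with the acidic, trans-disposed H-4), with DBU moving any Δ5(6) isomer into conjugation, leaves C-10 as the only ring stereocentre.

Step 8
Reactants: 12 methyl (4aR)-4a-[(3S)-5-{[tert-butyl(dimethyl)silyl]oxy}-3-methylpentyl]-5-oxo-2,3,4,4a,5,6,7,8-octahydronaphthalene-1-carboxylate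
Product: 14 methyl (4aR,6R)-4a-[(3S)-5-{[tert-butyl(dimethyl)silyl]oxy}-3-methylpentyl]-6-methyl-5-oxo-2,3,4,4a,5,6,7,8-octahydronaphthalene-1-carboxylate, via lithium enolate 13 (not isolated)
Conditions: LiN(i-Pr)2 (1.05 equiv), THF, −78 °C; MeI (1.5 equiv), −78 → −30 °C
Reagents that add atoms: iodomethane, CI
Why: regiospecific ketone enolate alkylation (C-10 is quaternary, so only C-8 can enolise) in which MeI enters anti to the axial C-10 side chain, giving the equatorial 8α-methyl that is also the thermodynamic epimer.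

Step 9
Reactants: 14 methyl (4aR,6R)-4a-[(3S)-5-{[tert-butyl(dimethyl)silyl]oxy}-3-methylpentyl]-6-methyl-5-oxo-2,3,4,4a,5,6,7,8-octahydronaphthalene-1-carboxylate
Product: 15 methyl (4aS,6R)-4a-[(3S)-5-{[tert-butyl(dimethyl)silyl]oxy}-3-methylpentyl]-6-methyl-5-methylidene-2,3,4,4a,5,6,7,8-octahydronaphthalene-1-carboxylate
Conditions: Zn, CH2Br2, TiCl4, THF/CH2Cl2, 0 → 25 °C
Reagents that add atoms: dibromomethane, BrCBr
Why: Takai–Lombardo methylenation uses a non-basic titanium methylene reagent that olefinates hindered, enolisable ketones without epimerising C-8 and leaves the ester untouched.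

Step 10
Reactants: 15 methyl (4aS,6R)-4a-[(3S)-5-{[tert-butyl(dimethyl)silyl]oxy}-3-methylpentyl]-6-methyl-5-methylidene-2,3,4,4a,5,6,7,8-octahydronaphthalene-1-carboxylate
Product: 17 methyl (1S,4aR,6R,8aR)-4a-[(3S)-5-{[tert-butyl(dimethyl)silyl]oxy}-3-methylpentyl]-1,6-dimethyl-5-methylidenedecahydronaphthalene-1-carboxylate, via lithium ester enolate 16 (not isolated)
Conditions: Li (2.5 equiv), NH3/THF, t-BuOH (1.0 equiv), −78 °C; isoprene; then MeI (5 equiv), −78 → −33 °C
Reagents that add atoms: iodomethane, CI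
Why: dissolving-metal reductive alkylation of the enoate, in which axial protonation at C-5 gives the trans-fused enolate (H-5 anti to the C-10 chain) and MeI attacks the exocyclic enolate from the equatorial α face away from the axial C-10 chain, so the ester ends axial (β) at C-4.

Step 11
Reactants: 17 methyl (1S,4aR,6R,8aR)-4a-[(3S)-5-{[tert-butyl(dimethyl)silyl]oxy}-3-methylpentyl]-1,6-dimethyl-5-methylidenedecahydronaphthalene-1-carboxylate
Product: 18 methyl (1S,5S,6R,8aR)-5-[(3S)-5-{[tert-butyl(dimethyl)silyl]oxy}-3-methylpentyl]-1,5,6-trimethyl-1,2,3,5,6,7,8,8a-octahydronaphthalene-1-carboxylate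
Conditions: [N,N′-bis(3,5-di-tert-butylsalicylidene)cyclohexane-1,2-diaminato]cobalt (divalent cobalt, 5 mol %), N-fluoro-2,4,6-trimethylpyridinium tetrafluoroborate (1.5 equiv), PhSiH3 (1.2 equiv), PhCF3, 0 → 25 °C
Reagents that add atoms: none
Why: Proposed new method: cobalt-hydride hydrogen-atom transfer to the exocyclic methylene gives the tertiary C-9 radical, which is oxidised through a tetravalent alkylcobalt to the C-9 cation (radical–polar crossover); the axial C-10 side chain, antiperiplanar to the empty orbital and pressed against the axial C-4 ester, then shifts suprafacially to the β face of C-9 (Wagner–Meerwein 1,2-shift, which fixes C-9 with the new methyl α), and the C-10 cation is deprotonated by the hindered collidine released from the oxidant at the open C-1 methylene rather than at the shielded C-5 methine, in a medium with no acid to equilibrate the alkene; the closest known reactions are Co(salen)/N-fluoropyridinium/silane radical–polar crossover hydrofunctionalisations and semipinacol shifts, and the acid-mediated Westphalen-type migration of an angular group.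

Step 12
Reactants: 18 methyl (1S,5S,6R,8aR)-5-[(3S)-5-{[tert-butyl(dimethyl)silyl]oxy}-3-methylpentyl]-1,5,6-trimethyl-1,2,3,5,6,7,8,8a-octahydronaphthalene-1-carboxylate
Product: 20 methyl (1S,5S,6R,8aR)-5-[(3S)-5-acetoxy-3-methylpentyl]-1,5,6-trimethyl-1,2,3,5,6,7,8,8a-octahydronaphthalene-1-carboxylate, via primary alcohol 19 (not isolated)
Conditions: Bu4NF (1.2 equiv), THF, 0 °C; then Ac2O (3 equiv), pyridine, DMAP (5 mol %), 25 °C
Reagents that add atoms: acetic anhydride, CC(=O)OC(C)=O
Why: fluoride desilylation followed by acylation of the liberated primary alkoxide in the same flask, under mild basic conditions that do not move the trisubstituted alkene or touch the hindered ester.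

**Compound list**
1 | 4-methyl-5,6-dihydro-2H-pyran-2-one | CC1=CC(=O)OCC1 | starting material
2 | (R)-4-methyltetrahydro-2H-pyran-2-one | C[C@@H]1CCOC(=O)C1 | intermediate
3 | (4R)-4-methyltetrahydro-2H-pyran-2-ol (anomer mixture) | C[C@@H]1CCOC(O)C1 | intermediate
4 | cyclohexane-1,3-dione | O=C1CCCC(=O)C1 | starting material
5 | 2-[(3S)-5-hydroxy-3-methylpentylidene]cyclohexane-1,3-dione (Knoevenagel adduct, not isolated) | O=C1CCCC(=O)C1=CC[C@H](C)CCO | intermediate
6 | 2-[(3S)-5-hydroxy-3-methylpentyl]cyclohexane-1,3-dione | O=C1CCCC(=O)C1CC[C@H](C)CCO | intermediate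
7 | acrolein | C=CC=O | starting material
8 | 3-{1-[(3S)-5-hydroxy-3-methylpentyl]-2,6-dioxocyclohexyl}propanal (not isolated) | O=CCCC1(CC[C@H](C)CCO)C(=O)CCCC1=O | intermediate
9 | methyl (2E)-5-{1-[(3S)-5-hydroxy-3-methylpentyl]-2,6-dioxocyclohexyl}pent-2-enoate | COC(=O)/C=C/CCC1(CC[C@H](C)CCO)C(=O)CCCC1=O | intermediate
10 | methyl (2E)-5-{1-[(3S)-5-{[tert-butyl(dimethyl)silyl]oxy}-3-methylpentyl]-2,6-dioxocyclohexyl}pent-2-enoate | COC(=O)/C=C/CCC1(CC[C@H](C)CCO[Si](C)(C)C(C)(C)C)C(=O)CCCC1=O | intermediate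
11 | methyl (1S,4aR,8aS)-4a-[(3S)-5-{[tert-butyl(dimethyl)silyl]oxy}-3-methylpentyl]-8a-hydroxy-5-oxodecahydronaphthalene-1-carboxylate (cis-fused ketol; 5β-OH, 4β-CO2Me, 10β-chain) | COC(=O)[C@H]1CCC[C@]2(CC[C@H](C)CCO[Si](C)(C)C(C)(C)C)C(=O)CCC[C@]12O | intermediate
12 | methyl (4aR)-4a-[(3S)-5-{[tert-butyl(dimethyl)silyl]oxy}-3-methylpentyl]-5-oxo-2,3,4,4a,5,6,7,8-octahydronaphthalene-1-carboxylate | COC(=O)C1=C2CCCC(=O)[C@@]2(CC[C@H](C)CCO[Si](C)(C)C(C)(C)C)CCC1 | intermediate
13 | lithium enolate of 12 at C-8/C-9 (not isolated) | [Li+].COC(=O)C1=C2CCC=C([O-])[C@@]2(CC[C@H](C)CCO[Si](C)(C)C(C)(C)C)CCC1 | intermediate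
14 | methyl (4aR,6R)-4a-[(3S)-5-{[tert-butyl(dimethyl)silyl]oxy}-3-methylpentyl]-6-methyl-5-oxo-2,3,4,4a,5,6,7,8-octahydronaphthalene-1-carboxylate (8α-methyl) | COC(=O)C1=C2CC[C@@H](C)C(=O)[C@@]2(CC[C@H](C)CCO[Si](C)(C)C(C)(C)C)CCC1 | intermediate
15 | methyl (4aS,6R)-4a-[(3S)-5-{[tert-butyl(dimethyl)silyl]oxy}-3-methylpentyl]-6-methyl-5-methylidene-2,3,4,4a,5,6,7,8-octahydronaphthalene-1-carboxylate | COC(=O)C1=C2CC[C@@H](C)C(=C)[C@@]2(CC[C@H](C)CCO[Si](C)(C)C(C)(C)C)CCC1 | intermediate
16 | lithium ester enolate from 15, trans-fused, 5α-H (not isolated; enolate geometry not defined) | [Li+].COC([O-])=C1CCC[C@@]2(CC[C@H](C)CCO[Si](C)(C)C(C)(C)C)[C@H]1CC[C@@H](C)C2=C | intermediate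
17 | methyl (1S,4aR,6R,8aR)-4a-[(3S)-5-{[tert-butyl(dimethyl)silyl]oxy}-3-methylpentyl]-1,6-dimethyl-5-methylidenedecahydronaphthalene-1-carboxylate (trans-decalin; 4β-CO2Me, 4α-Me, 5α-H, 8α-Me, 10β-chain) | COC(=O)[C@@]1(C)CCC[C@@]2(CC[C@H](C)CCO[Si](C)(C)C(C)(C)C)[C@H]1CC[C@@H](C)C2=C | intermediate
18 | methyl (1S,5S,6R,8aR)-5-[(3S)-5-{[tert-butyl(dimethyl)silyl]oxy}-3-methylpentyl]-1,5,6-trimethyl-1,2,3,5,6,7,8,8a-octahydronaphthalene-1-carboxylate | COC(=O)[C@@]1(C)CCC=C2[C@H]1CC[C@@H](C)[C@]2(C)CC[C@H](C)CCO[Si](C)(C)C(C)(C)C | intermediate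
19 | methyl (1S,5S,6R,8aR)-5-[(3S)-5-hydroxy-3-methylpentyl]-1,5,6-trimethyl-1,2,3,5,6,7,8,8a-octahydronaphthalene-1-carboxylate (not isolated) | COC(=O)[C@@]1(C)CCC=C2[C@H]1CC[C@@H](C)[C@]2(C)CC[C@H](C)CCO | intermediate
20 | methyl (1S,5S,6R,8aR)-5-[(3S)-5-acetoxy-3-methylpentyl]-1,5,6-trimethyl-1,2,3,5,6,7,8,8a-octahydronaphthalene-1-carboxylate (halimane locants 4S,5R,8R,9S,13S) | COC(=O)[C@@]1(C)CCC=C2[C@H]1CC[C@@H](C)[C@]2(C)CC[C@H](C)CCOC(C)=O | target

**Step count and risks**
Total steps: 12. Longest linear sequence: 12 (1 → 20); cyclohexane-1,3-dione and acrolein enter that sequence at steps 3 and 4.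

The three steps most likely to fail are 11, 6 and 10.

Step 11 (the new method). The risks are a competing hydride shift from C-8 to the C-9 cation, simple return to Δ8 alkenes, and deprotonation at C-5 to give the Δ5(10) isomer. The fallback uses known chemistry, sets out from 17 and rejoins the route at 20. Compound 17 is stirred in formic acid and then treated with K2CO3 in MeOH. These are classical solvolytic Wagner–Meerwein (Westphalen-type) conditions, under which the cation left at C-10 after the side-chain shift is trapped by solvent and the silyl ether is lost. This gives methyl 10β,15-dihydroxy diol F1 and its C-10 epimer, methyl 10α,15-dihydroxy diol F2, which are separated by chromatography. Ac2O/pyridine acetylates only the primary alcohol, giving the 10β-hydroxy 15-acetate F3 and the 10α-hydroxy 15-acetate F4. F3 is dehydrated with Burgess reagent: in a syn elimination only H-1β is syn to the 10β oxygen, because H-5 is α and C-9 carries no hydrogen. F4 is dehydrated with SOCl2/pyridine: in an anti elimination only H-1β is anti to the 10α oxygen. Both therefore converge on 20, with the alkene position fixed by stereochemistry rather than by the base.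

Step 6 (sense and level of stereoinduction with the long side chain). The fallback sets out from 10 and rejoins at 11. A ketoreductase (NADPH with glucose/glucose dehydrogenase recycling, or baker's yeast) reduces one of the two diastereotopic ketones of 10 to give the hydroxy ketone F5; this enzymatic desymmetrisation of 2,2-disubstituted cyclohexane-1,3-diones is well precedented. Stryker's reagent [(Ph3P)CuH]6 then effects an achiral reductive aldol cyclisation onto the only ketone left, giving the diol ester F6. Dess–Martin periodinane oxidises the secondary alcohol of F6 to return ketol 11; any C-4/C-5 diastereomers formed converge at 12.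

Step 10 (over-reduction of the ester and control of C-5/C-4 in one pot).

**Further compounds**
F1 | step 11 | methyl (1S,4aR,5S,6R,8aS)-4a-hydroxy-5-[(3S)-5-hydroxy-3-methylpentyl]-1,5,6-trimethyldecahydronaphthalene-1-carboxylate (10β-hydroxy diol) | COC(=O)[C@@]1(C)CCC[C@@]2(O)[C@H]1CC[C@@H](C)[C@]2(C)CC[C@H](C)CCO
F2 | step 11 | methyl (1S,4aS,5S,6R,8aS)-4a-hydroxy-5-[(3S)-5-hydroxy-3-methylpentyl]-1,5,6-trimethyldecahydronaphthalene-1-carboxylate (10α-hydroxy diol) | COC(=O)[C@@]1(C)CCC[C@]2(O)[C@H]1CC[C@@H](C)[C@]2(C)CC[C@H](C)CCO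
F3 | step 11 | methyl (1S,4aR,5S,6R,8aS)-5-[(3S)-5-acetoxy-3-methylpentyl]-4a-hydroxy-1,5,6-trimethyldecahydronaphthalene-1-carboxylate (10β-hydroxy 15-acetate) | COC(=O)[C@@]1(C)CCC[C@@]2(O)[C@H]1CC[C@@H](C)[C@]2(C)CC[C@H](C)CCOC(C)=O
F4 | step 11 | methyl (1S,4aS,5S,6R,8aS)-5-[(3S)-5-acetoxy-3-methylpentyl]-4a-hydroxy-1,5,6-trimethyldecahydronaphthalene-1-carboxylate (10α-hydroxy 15-acetate) | COC(=O)[C@@]1(C)CCC[C@]2(O)[C@H]1CC[C@@H](C)[C@]2(C)CC[C@H](C)CCOC(C)=O
F5 | step 6 | methyl (2E)-5-{(1R,2S)-1-[(3S)-5-{[tert-butyl(dimethyl)silyl]oxy}-3-methylpentyl]-2-hydroxy-6-oxocyclohexyl}pent-2-enoate | COC(=O)/C=C/CC[C@@]1(CC[C@H](C)CCO[Si](C)(C)C(C)(C)C)C(=O)CCC[C@@H]1O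
F6 | step 6 | methyl (1S,4aS,5S,8aS)-4a-[(3S)-5-{[tert-butyl(dimethyl)silyl]oxy}-3-methylpentyl]-5,8a-dihydroxydecahydronaphthalene-1-carboxylate | COC(=O)[C@H]1CCC[C@]2(CC[C@H](C)CCO[Si](C)(C)C(C)(C)C)[C@@H](O)CCC[C@]12O
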